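**Retrosynthetic overview**
1. The last bond is C1–C8, which closes ring B. The C8 tertiary cation of the presumed biosynthesis is trapped by C1 of a dearomatised acylphloroglucinol. The cation is stored as a C8–O pyran ether and released by a silyl triflate (formal 1,3 O-to-C shift), so no proton reaches the four alkenes.
2. The C5 quaternary centre comes from alkylative dearomatisation of a chroman with (R)-lavandulyl triflate. The C7 centre inside the fused pyran steers the face and gives the 7-endo series.
3. The chroman comes from prenylated 2,4,6-trihydroxy-3'-methoxybenzophenone and hydrochlorinated (S)-lavandulol, by C-alkylation and then SN1 closure on the para oxygen.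
4. C7 and the side-chain centre have opposite sense. Both antipodes of one racemic lavandulic acid are therefore used, split as oxazolidinone imides.
5. Ring order: ring A is bought (phloroglucinol), then the temporary pyran ring P forms, then ring B closes as ring P opens.

Assumption: the enol is drawn as in the target string (the tautomers equilibrate). PPAP numbering is used throughout: C1 prenyl bridgehead, C5 lavandulyl bridgehead, C7 CH, C8 CMe2, C9 bridge ketone.

**Step 1**
Reactants: 1 3-methylbut-2-enoic acid; 2 prenyl bromide
Product: 3 (±)-lavandulic acid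
Conditions: LiN(iPr)2 (2.2 equiv), THF, −78 → 0 °C; 2, −78 °C → rt; aq. HCl
Reagents that add atoms: none
Why: Deconjugative α-alkylation of the lithium dienediolate, which takes up allylic halides at the α-carbon and moves the double bond out of conjugation; the new stereocentre is left racemic on purpose because both antipodes are consumed later in equal amounts.

**Step 2**
Reactants: 3 (±)-lavandulic acid; 4 (S)-4-benzyl-1,3-oxazolidin-2-one
Product: 6 (4S)-4-benzyl-3-[(2S)-5-methyl-2-(prop-1-en-2-yl)hex-4-enoyl]-1,3-oxazolidin-2-one; 7 its (2R)-epimer (separated on silica), via mixed pivalic anhydride 5 (not isolated)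
Conditions: t-BuCOCl, Et3N, THF, −20 °C; then LiCl, 4, −20 °C → rt; chromatography
Reagents that add atoms: none
Why: N-acylation of an Evans oxazolidinone through the mixed anhydride turns the racemate into two covalent diastereomers that differ next to the auxiliary and separate on silica (classical resolution), so 6 fixes the future C7 centre and 7 the future side-chain centre, the assignment being checked by the sign of rotation of 8 and 9.

**Step 3**
Reactants: 6 (2S)-imide
Product: 8 (S)-lavandulol
Conditions: LiBH4, H2O (2 equiv), Et2O, 0 °C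
Reagents that add atoms: none
Why: Reductive cleavage of the N-acyl oxazolidinone by LiBH4 attacks only the exocyclic imide carbonyl, does not enolise the α-centre and leaves both alkenes alone, so the (2S) centre is carried over unchanged.

**Step 4**
Reactants: 7 (2R)-imide
Product: 9 (R)-lavandulol
Conditions: LiBH4, H2O (2 equiv), Et2O, 0 °C
Reagents that add atoms: none
Why: The same reductive auxiliary cleavage as in step 3, again without enolisation, so the (2R) centre is carried over unchanged.

**Step 5**
Reactants: 8 (S)-lavandulol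
Product: 10 (2R)-2-(2-chloropropan-2-yl)-5-methylhex-4-en-1-ol
Conditions: Co(BF4)2·6H2O (5 mol %), potassium 2-[(3,5-di-tert-butyl-2-hydroxybenzylidene)amino]-2,2-diphenylacetate (5 mol %), t-BuOOH (cat.), PhSiH3 (1.0 equiv), TsCl (1.2 equiv), EtOH, rt
Reagents that add atoms: p-toluenesulfonyl chloride, Cc1ccc(cc1)S(=O)(=O)Cl
Why: Cobalt hydride hydrogen-atom-transfer (Mukaiyama-type) Markovnikov hydrochlorination, in which the hydride adds to the unhindered 1,1-disubstituted alkene much faster than to the trisubstituted prenyl alkene and the tertiary radical takes chlorine from TsCl; the neighbouring stereocentre is untouched (S becomes R only because CMe2Cl outranks CH2OH).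

**Step 6**
Reactants: 11 phloroglucinol; 12 3-methoxybenzoyl chloride
Product: 13 (3-methoxyphenyl)(2,4,6-trihydroxyphenyl)methanone
Conditions: AlCl3 (4 equiv), PhNO2, 60 °C; aq. HCl
Reagents that add atoms: none
Why: Friedel–Crafts acylation of the symmetric electron-rich arene stops after one acylation because the chelated ketone deactivates the ring, and the meta methyl ether is not chelated to aluminium and survives.

**Step 7**
Reactants: 13 benzophenone; 2 prenyl bromide
Product: 14 (3-methoxyphenyl)[2,4,6-trihydroxy-3-(3-methylbut-2-enyl)phenyl]methanone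
Conditions: KOH (1.1 equiv), H2O, 0 °C → rt, 2 (0.9 equiv)
Reagents that add atoms: none
Why: C-alkylation of the phloroglucinolate monoanion in water, where hydrogen bonding shields oxygen so the soft allylic bromide is taken up at carbon; the two free ring positions are equivalent and limiting bromide keeps diprenylation low.

**Step 8**
Reactants: 10 chloro alcohol; 14 prenyl benzophenone
Product: 17 [(3R)-5,7-dihydroxy-2,2-dimethyl-3,8-bis(3-methylbut-2-enyl)chroman-6-yl](3-methoxyphenyl)methanone, via chloro triflate 15 (not isolated), via open-chain chloride 16 (not isolated)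
Conditions: 10, Tf2O, 2,6-lutidine, CH2Cl2, −78 °C; cannulated into 14, LiN(SiMe3)2 (4.1 equiv), THF–PhMe, 0 °C → rt; then (CF3)2CHOH, 40 °C; aq. NH4Cl
Reagents that add atoms: none
Why: Lithium phenoxide C-alkylation at the only free ring CH by the primary triflate (re-aromatisation follows), then SN1 etherification in which the ionising, non-nucleophilic alcohol ionises only the tertiary chloride and the para oxygen closes the six-membered ring, since it carries the charge of the mono-lithium salt while both ortho hydroxyls are chelated to the ketone; LiCl leaves so no acid forms, and the C7 centre is a spectator.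

**Step 9**
Reactants: 9 (R)-lavandulol; 17 chroman
Product: 19 (3R,4aS)-7-hydroxy-6-(3-methoxybenzoyl)-2,2-dimethyl-3,8-bis(3-methylbut-2-enyl)-4a-[(2S)-5-methyl-2-(prop-1-en-2-yl)hex-4-enyl]-3,4-dihydro-2H-chromen-5(4aH)-one, via (R)-lavandulyl triflate 18 (not isolated)
Conditions: 9, Tf2O, 2,6-lutidine, CH2Cl2, −78 °C; cannulated into 17, LiN(SiMe3)2 (3.1 equiv), THF–PhMe, 0 °C → rt; aq. NH4Cl
Reagents that add atoms: none
Why: Alkylative dearomatisation of the acylphloroglucinol dianion, in which C4a (substituent tied back into the ring) is less shielded than the prenyl-bearing C8 and the triflate adds axially to the half-chair that keeps the C7 prenyl equatorial, on the face of the axial C7–H, because the other face runs through a boat against the axial C8 methyl; this puts the lavandulyl group trans to the C7 prenyl and sets C5 as (4aS), the 7-endo relationship of the target.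

**Step 10**
Reactants: 19 pyran dienone methyl ether
Product: 20 (3R,4aS)-7-hydroxy-6-(3-hydroxybenzoyl) analogue of 19
Conditions: LiPPh2 (3 equiv, 0.5 M in THF), THF, rt; aq. NH4Cl
Reagents that add atoms: none
Why: SN2 demethylation of the aryl methyl ether by the soft phosphide, in which the first equivalent turns the acidic enol into an unreactive enolate, the tertiary pyran ether offers no SN2 path and the alkenes are inert, so no stereocentre is affected.

**Step 11**
Reactants: 20 pyran dienone phenol
Product: 23 target, (1R,5R,7R)-4-hydroxy-3-(3-hydroxybenzoyl)-8,8-dimethyl-1,7-bis(3-methylbut-2-enyl)-5-[(2S)-5-methyl-2-(prop-1-en-2-yl)hex-4-enyl]bicyclo[3.3.1]non-3-ene-2,9-dione, via bis-silyl pyran 21 (not isolated), via bis-silyl bicycle 22 (not isolated)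
Conditions: Me3SiOTf (3 equiv), 2,6-di-tert-butyl-4-methylpyridine (3 equiv), CH2Cl2, −78 → 0 °C; then NaHCO3, MeOH, 0 °C
Reagents that add atoms: none
Why: Proposed new method: silylation of the dienone carbonyl turns the tertiary-alkyl vinylogous ester into a leaving group (as Me3SiOTf does with tert-butyl esters and ethers), so only the C8–O bond ionises while the hindered pyridine traps every proton that could touch the four alkenes; the C8 tertiary cation of the presumed biosynthesis is held over the ring face fixed by C5 and is trapped irreversibly by the silyl dienol ether carbon C1 (closest known types: Reetz tert-alkylation of silyl enol ethers and Lewis-acid 1,3 O-to-C rearrangements), oxygen recapture being reversible, and C1 is set because the three-atom tether can bridge only one face while C5, C7 and the side-chain centre are untouched.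

**Compound list**
1 | 3-methylbut-2-enoic acid | CC(C)=CC(=O)O | starting material
2 | prenyl bromide (1-bromo-3-methylbut-2-ene) | CC(C)=CCBr | starting material
3 | (±)-lavandulic acid, racemic 5-methyl-2-(prop-1-en-2-yl)hex-4-enoic acid | C=C(C)C(CC=C(C)C)C(=O)O | intermediate
4 | (S)-4-benzyl-1,3-oxazolidin-2-one | O=C1N[C@@H](Cc2ccccc2)CO1 | starting material
5 | racemic lavandulic pivalic mixed anhydride (not isolated) | C=C(C)C(CC=C(C)C)C(=O)OC(=O)C(C)(C)C | intermediate
6 | (4S)-4-benzyl-3-[(2S)-5-methyl-2-(prop-1-en-2-yl)hex-4-enoyl]-1,3-oxazolidin-2-one | C=C(C)[C@H](CC=C(C)C)C(=O)N1[C@@H](Cc2ccccc2)COC1=O | intermediate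
7 | (4S)-4-benzyl-3-[(2R)-5-methyl-2-(prop-1-en-2-yl)hex-4-enoyl]-1,3-oxazolidin-2-one | C=C(C)[C@@H](CC=C(C)C)C(=O)N1[C@@H](Cc2ccccc2)COC1=O | intermediate
8 | (S)-lavandulol | C=C(C)[C@H](CC=C(C)C)CO | intermediate
9 | (R)-lavandulol | C=C(C)[C@@H](CC=C(C)C)CO | intermediate
10 | (2R)-2-(2-chloropropan-2-yl)-5-methylhex-4-en-1-ol | CC(C)(Cl)[C@H](CC=C(C)C)CO | intermediate
11 | phloroglucinol | Oc1cc(O)cc(O)c1 | starting material
12 | 3-methoxybenzoyl chloride | COc1cccc(C(=O)Cl)c1 | starting material
13 | (3-methoxyphenyl)(2,4,6-trihydroxyphenyl)methanone | COc1cccc(C(=O)c2c(O)cc(O)cc2O)c1 | intermediate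
14 | (3-methoxyphenyl)[2,4,6-trihydroxy-3-(3-methylbut-2-enyl)phenyl]methanone | COc1cccc(C(=O)c2c(O)cc(O)c(CC=C(C)C)c2O)c1 | intermediate
15 | (2R)-2-(2-chloropropan-2-yl)-5-methylhex-4-enyl triflate (not isolated) | CC(C)(Cl)[C@H](CC=C(C)C)COS(=O)(=O)C(F)(F)F | intermediate
16 | {3-[(2R)-2-(2-chloropropan-2-yl)-5-methylhex-4-enyl]-2,4,6-trihydroxy-5-(3-methylbut-2-enyl)phenyl}(3-methoxyphenyl)methanone (not isolated) | COc1cccc(C(=O)c2c(O)c(CC=C(C)C)c(O)c(C[C@@H](CC=C(C)C)C(C)(C)Cl)c2O)c1 | intermediate
17 | [(3R)-5,7-dihydroxy-2,2-dimethyl-3,8-bis(3-methylbut-2-enyl)chroman-6-yl](3-methoxyphenyl)methanone | COc1cccc(C(=O)c2c(O)c(CC=C(C)C)c3OC(C)(C)[C@H](CC=C(C)C)Cc3c2O)c1 | intermediate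
18 | (R)-lavandulyl triflate (not isolated) | C=C(C)[C@@H](CC=C(C)C)COS(=O)(=O)C(F)(F)F | intermediate
19 | (3R,4aS)-pyran dienone methyl ether, lavandulyl at C4a trans to the C3 prenyl | C=C(C)[C@@H](CC=C(C)C)C[C@@]12C[C@@H](CC=C(C)C)C(C)(C)OC2=C(CC=C(C)C)C(O)=C(C(=O)c3cccc(OC)c3)C1=O | intermediate
20 | (3R,4aS)-pyran dienone phenol | C=C(C)[C@@H](CC=C(C)C)C[C@@]12C[C@@H](CC=C(C)C)C(C)(C)OC2=C(CC=C(C)C)C(O)=C(C(=O)c3cccc(O)c3)C1=O | intermediate
21 | 7-O,3'-O-bis(trimethylsilyl) ether of 20 (not isolated) | C=C(C)[C@@H](CC=C(C)C)C[C@@]12C[C@@H](CC=C(C)C)C(C)(C)OC2=C(CC=C(C)C)C(O[Si](C)(C)C)=C(C(=O)c3cccc(O[Si](C)(C)C)c3)C1=O | intermediate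
22 | 4-O,3'-O-bis(trimethylsilyl) ether of 23 (not isolated) | C=C(C)[C@@H](CC=C(C)C)C[C@@]12C[C@@H](CC=C(C)C)C(C)(C)[C@@](CC=C(C)C)(C(=O)C(C(=O)c3cccc(O[Si](C)(C)C)c3)=C1O[Si](C)(C)C)C2=O | intermediate
23 | CNP0103487.1, (1R,5R,7R), side chain (2S), C7 prenyl endo | C=C(C)[C@@H](CC=C(C)C)C[C@@]12C[C@@H](CC=C(C)C)C(C)(C)[C@@](CC=C(C)C)(C(=O)C(C(=O)c3cccc(O)c3)=C1O)C2=O | target

**Step count and risks**
Total step count: 11. Longest linear sequence: 8 (steps 1, 2, 3, 5, 8, 9, 10, 11).

**Most likely to fail, first: step 11.** The cation may lose a proton instead of closing the ring. That gives the achiral gem-dilavandulyl dienone, a dead end that cannot re-enter because no acid is present. The cation may also be taken up by the aroyl-bearing carbon (type A skeleton), or simply return to oxygen.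

The fallback gives up the pyran as cation store and uses the carbon–chlorine bond instead.
- It sets out from 16, isolated by stopping step 8 before the (CF3)2CHOH stage.
- 16 is dearomatised with 18 and LiN(SiMe3)2 as in step 9 to the open-chain chloride dienone F1. The C5 epimers now have to be separated, because no ring steers the face.
- AgOTf and 2,6-di-tert-butyl-4-methylpyridine in CH2Cl2 at −78 °C ionise only the C–Cl bond, far below the temperature at which an ether ionises. The free enol then closes C1–C8 to the O-methyl ether of the target F2.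
- LiPPh2 as in step 10 gives 23, where the fallback rejoins the route.

**Second: step 9.** Alkylation may go to the prenyl-bearing C8 or to oxygen instead of C4a.

The fallback postpones the C1 prenyl group and holds its place with bromine.
- It sets out from 13 and 15 under the conditions of step 8. These give the prenyl-free open-chain chloride F3 (not isolated) and then the 8-unsubstituted chroman F4.
- NBS in CH2Cl2 at −78 °C gives the 8-bromochroman F5.
- 18 and LiN(SiMe3)2 then give the bromo dienone F6, since C4a is now the only alkyl-bearing nucleophilic carbon.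
- Pd(PPh3)4 and tributyl(3-methylbut-2-enyl)stannane in DMF at 60 °C replace bromine by prenyl and return to the route at 19.

**Third: step 8.** The hindered triflate may alkylate oxygen, or the ring may close on an ortho oxygen.

The fallback changes the way the C8–O bond is made, from chloride ionisation to a radical-polar crossover, and makes step 5 unnecessary.
- It sets out from 8 and 14. Compound 8 is converted into (S)-lavandulyl triflate F7, which is flatter and less hindered.
- F7 C-alkylates the lithium salt of 14 to the lavandulyl benzophenone F8.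
- N,N'-bis(3,5-di-tert-butylsalicylidene)-1,2-cyclohexanediaminocobalt (cat.), N-fluoro-2,4,6-trimethylpyridinium triflate and (Me2SiH)2O in PhCF3 hydroalkoxylate only the 1,1-disubstituted alkene with the free para hydroxyl. This returns to the route at 17.

**Further compounds**
F1 | step 11 | open-chain chloride dienone, C5 configured as in 23 | C=C(C)[C@@H](CC=C(C)C)C[C@]1(C[C@@H](CC=C(C)C)C(C)(C)Cl)C(=O)C(CC=C(C)C)=C(O)C(C(=O)c2cccc(OC)c2)=C1O
F2 | step 11 | O-methyl ether of the target | C=C(C)[C@@H](CC=C(C)C)C[C@@]12C[C@@H](CC=C(C)C)C(C)(C)[C@@](CC=C(C)C)(C(=O)C(C(=O)c3cccc(OC)c3)=C1O)C2=O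
F3 | step 9 | prenyl-free open-chain chloride | COc1cccc(C(=O)c2c(O)cc(O)c(C[C@@H](CC=C(C)C)C(C)(C)Cl)c2O)c1
F4 | step 9 | 8-unsubstituted (3R)-chroman | COc1cccc(C(=O)c2c(O)cc3OC(C)(C)[C@H](CC=C(C)C)Cc3c2O)c1
F5 | step 9 | 8-bromo-(3R)-chroman | COc1cccc(C(=O)c2c(O)c(Br)c3OC(C)(C)[C@H](CC=C(C)C)Cc3c2O)c1
F6 | step 9 | (3R,4aS)-8-bromo pyran dienone | C=C(C)[C@@H](CC=C(C)C)C[C@@]12C[C@@H](CC=C(C)C)C(C)(C)OC2=C(Br)C(O)=C(C(=O)c3cccc(OC)c3)C1=O
F7 | step 8 | (S)-lavandulyl triflate | C=C(C)[C@H](CC=C(C)C)COS(=O)(=O)C(F)(F)F
F8 | step 8 | lavandulyl benzophenone from (S)-lavandulol | COc1cccc(C(=O)c2c(O)c(CC=C(C)C)c(O)c(C[C@@H](CC=C(C)C)C(C)=C)c2O)c1
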